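**Plan**
- Retrosynthetic cuts, in order: the MOM acetal on ring B; the two prenyl C–C bonds at C3 and C5 (each traced back to an aryl 1,1-dimethylallyl ether through a Claisen shift); the C1–C6 bond of ring A (Claisen condensation of a masked tetraketide); the C1–C7 bond between the chain and the aroyl carbon.
- Forward order: ring B is bought as methyl 3-hydroxybenzoate. The chain is joined at C1–C7 by acylating the 6-methyl group of 4-methoxy-6-methyl-2-pyrone. Ring A then closes at C1–C6. The prenyl groups are added by double etherification, semi-hydrogenation and a double Claisen shift, and MOM removal ends the route.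
- Enabling feature: ring A is the phloroglucinol of a benzoate-primed tetraketide. C1 carries the aroyl carbon C7; C2, C4 and C6 carry oxygen; only the C4 oxygen is methylated. A 4-methoxy-2-pyrone therefore serves as the masked ester: its C4–OMe becomes the ring C4–OMe and its lactone carbonyl becomes C6.
- Stereochemistry: the target has no stereocentre and no stereogenic double bond. The only geometric element on the way is the enol-ether alkene of the ring-opened ester, fixed by the pyrone ring (E by the sequence rules, with the ester cis to the diketone chain).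

Key step: step 3

Step 1
Reactants: 1 methyl 3-hydroxybenzoate
Product: 2 methyl 3-(methoxymethoxy)benzoate
Conditions: MOMCl, iPr2NEt, CH2Cl2, 0 °C to rt
Reagents that add atoms: chloromethyl methyl ether (MOMCl), COCCl
Why: Williamson-type O-alkylation of the only phenol under amine base should give the MOM acetal, which tolerates the strong base, hot methoxide, hydrogenation and heat of the later steps.

Step 2
Reactants: 3 4-methoxy-6-methyl-2H-pyran-2-one; 2 methyl 3-(methoxymethoxy)benzoate
Product: 5 4-methoxy-6-{2-[3-(methoxymethoxy)phenyl]-2-oxoethyl}-2H-pyran-2-one, via 6-(lithiomethyl)-4-methoxy-2H-pyran-2-one 4 (not isolated)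
Conditions: LDA (LiN(iPr)2, 2.2 equiv), THF, −78 °C; then 2, −78 to −20 °C; AcOH quench
Reagents that add atoms: none
Why: Lithium diisopropylamide deprotonates the 6-methyl group (vinylogous to the lactone carbonyl), and the carbanion undergoes a crossed Claisen condensation with the non-enolisable aryl ester; the second equivalent of base holds the more acidic keto-methylene product as its enolate, which guards against double acylation.

Step 3
Reactants: 5 4-methoxy-6-{2-[3-(methoxymethoxy)phenyl]-2-oxoethyl}-2H-pyran-2-one
Product: 7 (2,6-dihydroxy-4-methoxyphenyl)[3-(methoxymethoxy)phenyl]methanone, via ring-opened methyl ester 6 (not isolated)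
Conditions: Mg(OMe)2 (excess), MeOH, reflux; then AcOH/H2O, 0 °C
Reagents that add atoms: none
Why: Methoxide adds to the lactone carbonyl and opens the 2-pyrone to methyl ester 6, whose enol-ether double bond keeps the ring geometry (ester cis to the diketone chain) and whose 1,3-diketone is held as a magnesium chelate. The central carbon of that chelated diketone (future C1) then attacks the ester carbonyl (future C6) in a 6-exo-trig Claisen condensation of the Dieckmann type, and loss of methoxide followed by enolisation of the two ring carbonyls gives aromatic ring A. The closest known reaction type is the Mg(OMe)2-mediated Claisen cyclisation of 3,5,7-trioxo esters and their pyrone forms to acylphloroglucinols. No stereocentre is formed. The selectivity needed is C-acylation over O-acylation (re-closure to the 2-pyrone or closure to a 4-pyranone); magnesium chelation makes the diketone carbon the nucleophile, and the aldol alternative is disfavoured because its donor carbon is the enol-ether CH and its acceptor is a deactivated aryl ketone. Because the C4 oxygen arrives as a methyl enol ether, it ends up as the only methylated oxygen of the phloroglucinol without any selective methylation.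

Step 4
Reactants: 7 (2,6-dihydroxy-4-methoxyphenyl)[3-(methoxymethoxy)phenyl]methanone; 8 3-chloro-3-methylbut-1-yne (first equivalent)
Product: 10 {4-methoxy-2,6-bis[(2-methylbut-3-yn-2-yl)oxy]phenyl}[3-(methoxymethoxy)phenyl]methanone, via mono-propargyl ether 9 (not isolated)
Conditions: 8 (3 equiv in all), DBU (3 equiv), CuCl2·2H2O (cat.), MeCN, 0 °C to rt
Reagents that add atoms: 3-chloro-3-methylbut-1-yne (second equivalent of 8, consumed in the etherification of 9), CC(C)(Cl)C#C
Why: Copper-catalysed propargylic etherification of the tertiary chloride by the DBU phenoxides is the standard entry to aryl 1,1-dimethylpropargyl ethers; one equivalent of 8 converts 7 into mono-ether 9 and a second equivalent converts 9 into bis-ether 10, and because the reaction runs at or below room temperature both ortho-acyl phenols should be etherified without premature rearrangement to chromenes.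

Step 5
Reactants: 10 {4-methoxy-2,6-bis[(2-methylbut-3-yn-2-yl)oxy]phenyl}[3-(methoxymethoxy)phenyl]methanone
Product: 11 {4-methoxy-2,6-bis[(2-methylbut-3-en-2-yl)oxy]phenyl}[3-(methoxymethoxy)phenyl]methanone
Conditions: H2 (1 atm), Pd/CaCO3 poisoned with Pb(OAc)2 (Lindlar catalyst), quinoline, EtOAc, rt
Reagents that add atoms: none
Why: Lindlar semi-hydrogenation should stop both terminal alkynes at the alkene with quinoline as moderator, leaving the diaryl ketone, the aryl ethers and the MOM acetal untouched.

Step 6
Reactants: 11 {4-methoxy-2,6-bis[(2-methylbut-3-en-2-yl)oxy]phenyl}[3-(methoxymethoxy)phenyl]methanone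
Product: 13 [2,6-dihydroxy-4-methoxy-3,5-bis(3-methylbut-2-en-1-yl)phenyl][3-(methoxymethoxy)phenyl]methanone, via mono-rearranged phenol 12 (not isolated)
Conditions: PhNEt2, 130–150 °C, Ar
Reagents that add atoms: none
Why: Two successive aromatic Claisen rearrangements ([3,3] shifts) should move each 1,1-dimethylallyl unit with allylic inversion to its free ortho carbon (C3, then C5), because a shift to the aroyl-bearing C1 gives a dienone that cannot tautomerise and reverts, so both units arrive as linear prenyl groups next to regenerated, chelated phenols.

Step 7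
Reactants: 13 [2,6-dihydroxy-4-methoxy-3,5-bis(3-methylbut-2-en-1-yl)phenyl][3-(methoxymethoxy)phenyl]methanone
Product: 14 [2,6-dihydroxy-4-methoxy-3,5-bis(3-methylbut-2-en-1-yl)phenyl](3-hydroxyphenyl)methanone
Conditions: 3 M HCl (aq.), MeOH, 40 °C
Reagents that add atoms: none
Why: Acid-catalysed acetal exchange with methanol (MOM cleavage) should free the ring B phenol, and dilute acid at moderate temperature is the usual way to remove MOM from prenylated phenols without cyclising the ortho-prenyl phenols to chromans.

**Compound list**
1 | methyl 3-hydroxybenzoate | COC(=O)c1cccc(O)c1 | starting material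
2 | methyl 3-(methoxymethoxy)benzoate | COCOc1cccc(C(=O)OC)c1 | intermediate
3 | 4-methoxy-6-methyl-2H-pyran-2-one | COC1=CC(=O)OC(C)=C1 | starting material
4 | 6-(lithiomethyl)-4-methoxy-2H-pyran-2-one (lithiated pyrone, not isolated) | [Li]CC1=CC(OC)=CC(=O)O1 | intermediate
5 | 4-methoxy-6-{2-[3-(methoxymethoxy)phenyl]-2-oxoethyl}-2H-pyran-2-one | COC1=CC(=O)OC(CC(=O)c2cccc(OCOC)c2)=C1 | intermediate
6 | methyl (2E)-3-methoxy-7-[3-(methoxymethoxy)phenyl]-5,7-dioxohept-2-enoate (present as its magnesium chelate, not isolated) | COC(=O)/C=C(/OC)CC(=O)CC(=O)c1cccc(OCOC)c1 | intermediate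
7 | (2,6-dihydroxy-4-methoxyphenyl)[3-(methoxymethoxy)phenyl]methanone | COCOc1cccc(C(=O)c2c(O)cc(OC)cc2O)c1 | intermediate
8 | 3-chloro-3-methylbut-1-yne | CC(C)(Cl)C#C | starting material
9 | {2-hydroxy-4-methoxy-6-[(2-methylbut-3-yn-2-yl)oxy]phenyl}[3-(methoxymethoxy)phenyl]methanone (mono-propargyl ether, not isolated) | COCOc1cccc(C(=O)c2c(O)cc(OC)cc2OC(C)(C)C#C)c1 | intermediate
10 | {4-methoxy-2,6-bis[(2-methylbut-3-yn-2-yl)oxy]phenyl}[3-(methoxymethoxy)phenyl]methanone | COCOc1cccc(C(=O)c2c(OC(C)(C)C#C)cc(OC)cc2OC(C)(C)C#C)c1 | intermediate
11 | {4-methoxy-2,6-bis[(2-methylbut-3-en-2-yl)oxy]phenyl}[3-(methoxymethoxy)phenyl]methanone | COCOc1cccc(C(=O)c2c(OC(C)(C)C=C)cc(OC)cc2OC(C)(C)C=C)c1 | intermediate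
12 | {2-hydroxy-4-methoxy-3-(3-methylbut-2-en-1-yl)-6-[(2-methylbut-3-en-2-yl)oxy]phenyl}[3-(methoxymethoxy)phenyl]methanone (mono-rearranged phenol, not isolated) | COCOc1cccc(C(=O)c2c(O)c(CC=C(C)C)c(OC)cc2OC(C)(C)C=C)c1 | intermediate
13 | [2,6-dihydroxy-4-methoxy-3,5-bis(3-methylbut-2-en-1-yl)phenyl][3-(methoxymethoxy)phenyl]methanone | COCOc1cccc(C(=O)c2c(O)c(CC=C(C)C)c(OC)c(CC=C(C)C)c2O)c1 | intermediate
14 | [2,6-dihydroxy-4-methoxy-3,5-bis(3-methylbut-2-en-1-yl)phenyl](3-hydroxyphenyl)methanone | COc1c(CC=C(C)C)c(O)c(C(=O)c2cccc(O)c2)c(O)c1CC=C(C)C | target

Total step count: 7.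
Longest linear sequence: 7 steps (1 → 2 → 5 → 7 → 10 → 11 → 13 → 14); pyrone 3 enters at step 2 and chloride 8 at step 4.

**Steps most likely to fail**

Step 4. Once the first bulky tertiary ether is in place, the remaining phenol is hydrogen-bonded to the carbonyl and shielded, so the reaction may stall at the mono-ether, and C-propargylation of the electron-rich ring may compete. The fallback sets out from 7 and returns at 13, replacing steps 4 to 6. Allyl bromide (2 equiv or more) with K2CO3 in DMF should etherify both phenols cleanly, since the electrophile is primary and unhindered, giving [4-methoxy-2,6-bis(prop-2-en-1-yloxy)phenyl][3-(methoxymethoxy)phenyl]methanone F1. Heating in PhNEt2 at about 190 °C should bring about the double aromatic Claisen rearrangement to [2,6-dihydroxy-4-methoxy-3,5-di(prop-2-en-1-yl)phenyl][3-(methoxymethoxy)phenyl]methanone F2. Cross-metathesis with excess 2-methylbut-2-ene (second-generation Grubbs catalyst, RuCl2(=CHPh)(PCy3)(H2IMes), CH2Cl2, 40 °C) then turns each allyl group into a prenyl group and gives 13.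

Step 3. The opened chain may close again through oxygen (back to the 2-pyrone, or by addition–elimination at the enol-ether carbon to a 4-pyranone), or methoxide may cleave the diketone by a retro-Claisen reaction before the carbon–carbon bond forms. The fallback sets out from ester 2 and returns at 7, replacing steps 2 and 3. It uses the same C1–C6 Claisen folding on the free triketide and adds the methyl ether afterwards. Commercial 4-hydroxy-6-methyl-2H-pyran-2-one is deprotonated with LDA (3 equiv) at oxygen and at the 6-methyl group and acylated with 2 to give 4-hydroxy-6-{2-[3-(methoxymethoxy)phenyl]-2-oxoethyl}-2H-pyran-2-one F3. Mg(OMe)2 in refluxing methanol should open this pyrone to the 3,5,7-trioxo ester and fold it to [3-(methoxymethoxy)phenyl](2,4,6-trihydroxyphenyl)methanone F4. Dimethyl sulfate (1 equiv) with K2CO3 in acetone should then methylate mainly the 4-hydroxyl, which is the most acidic and the only one not hydrogen-bonded to the ketone, giving 7.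

Step 6. Thermal fragmentation of the tertiary allyl ethers (loss of isoprene), onward migration of an allyl unit from the blocked C1 position to the para carbon, and cyclisation of the freshly formed ortho-prenyl phenols onto their alkenes may compete with the second sigmatropic shift. The fallback sets out from 7 and returns at 13, replacing steps 4 to 6 by one electrophilic alkylation. The dianion of 7 in aqueous KOH at 0 °C to rt is treated with 1-bromo-3-methylbut-2-ene (2 equiv or more), and direct C-prenylation at the two activated positions C3 and C5 of the phloroglucinol nucleus should give 13. Mono- and O-alkylated material would be separated and recycled. This fallback makes no compound outside the compound list (F0).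

**Further compounds**
F1 | step 4 | [4-methoxy-2,6-bis(prop-2-en-1-yloxy)phenyl][3-(methoxymethoxy)phenyl]methanone | COCOc1cccc(C(=O)c2c(OCC=C)cc(OC)cc2OCC=C)c1
F2 | step 4 | [2,6-dihydroxy-4-methoxy-3,5-di(prop-2-en-1-yl)phenyl][3-(methoxymethoxy)phenyl]methanone | COCOc1cccc(C(=O)c2c(O)c(CC=C)c(OC)c(CC=C)c2O)c1
F3 | step 3 | 4-hydroxy-6-{2-[3-(methoxymethoxy)phenyl]-2-oxoethyl}-2H-pyran-2-one | COCOc1cccc(C(=O)CC2=CC(O)=CC(=O)O2)c1
F4 | step 3 | [3-(methoxymethoxy)phenyl](2,4,6-trihydroxyphenyl)methanone | COCOc1cccc(C(=O)c2c(O)cc(O)cc2O)c1
F0 | step 6 | none | none
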